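The ratio to watch in these two flasks is c(isomer of the product) over c(target), which starts at nothing and climbs towards the equilibrium constant of the isomerisation at a pace of its own.

all flasks: starting material 20 mM; reagent 30.0 mM; second substrate 4.00 mM; time 10 h
- Tuesday's: temperature 20 °C
- Sunday's: temperature 35 °C

    target ⇌ isomer of the product (K1 = 2.1, k1 = 7.0 × 10⁻⁶ s⁻¹, Ea1 = 96.0 kJ mol⁻¹, ΔH1 = −11.0 kJ mol⁻¹)
    second substrate + reagent → second product (k2 = 0.13 L mol⁻¹ s⁻¹, Ea2 = 51.0 kJ mol⁻¹)
    starting material ⇌ dormant form (K3 = 1.9, k3 = 4.6 × 10⁻⁵ s⁻¹, Ea3 = 99.0 kJ mol⁻¹, ΔH3 = −27.0 kJ mol⁻¹)
    starting material + reagent → target (k4 = 0.029 L mol⁻¹ s⁻¹, Ea4 = 61.0 kJ mol⁻¹)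
    2 second substrate → self-condensation product (k5 = 0.014 L mol⁻¹ s⁻¹, Ea5 = 47.0 kJ mol⁻¹)
    (constants at 20 °C)

- two of one species on the left: rate k times its square, two consumed each time
- the constants hold at 20 °C; other temperatures follow from the activation energies and enthalpies

- which flask leads in amount of target, in percent of the starting material charged ("all alike" within 1.5 percentage points) (Tuesday's / Sunday's / all alike)
- how much target is there at the end, in percent of the starting material charged: Tuesday's
- how much target is there at the end, in percent of the starting material charged: Sunday's

Is there enough reagent? Yes: 30.0 mM covers 20 mM of starting material and 4.00 mM of second substrate with 6.00 mM to spare, and second substrate, with the larger constant, takes its share early.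

How fast does target appear in Tuesday's flask? At the charged reagent, the step to target by itself halves starting material in 13.3 min, so making target is quick beside what follows.

What follows? Target and isomer of the product exchange, and the gap to equilibrium closes at the sum of the forward constant and the back constant, which is the forward constant over the equilibrium constant. Take ln 2 over that sum, the relaxation half-life, in which the gap between the share of target and its equilibrium share halves: for Tuesday's 18.6 h. At 35 °C the forward constant becomes 4.76 × 10⁻⁵ s⁻¹ and the equilibrium constant 1.69, so Sunday's half-life is 2.54 h.

Your first round? Put the charge into target at time zero. Tuesday's equilibrium share is 32.3%, and the gap shrinks over 10 h to leave 79.0%. Sunday's equilibrium share is 37.2%, leaving 41.3%.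

Where is that weak? Dormant form is no partner in the isomerisation step. Summing the ratio of the forward dormant constant to itself plus the making rate constant times c(reagent), as reagent falls to its spare amount, I estimate that 10.2% of Tuesday's charge is parked. Letting that decay by the back step, at the forward constant over the equilibrium constant, and ignoring any return to dormant form, my estimate for the end is 4.28%. Going round again, Tuesday's target is 75.6%. Sunday's back step from dormant form has a half-life of 0.642 h, short against the run, so I keep 41.3% there.

The forecast names Tuesday's, with 76% against 42%, on the ground that Sunday's isomerisation “runs close to its less favourable equilibrium”; its Sunday figure stands slightly above mine.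

The simulation gives 76.1% for Tuesday's and 42.0% for Sunday's, so Tuesday's leads. Sunday's flask falls short through the isomerisation, since without that step its target stands at >99.9%. Sunday's relaxation half-life is short against the run, so that flask stands near thermodynamic control, whereas Tuesday's 18.6 h is longer than the run, so Tuesday's flask is read under kinetic control. In the neighbour like Sunday's kept at 10 °C, the half-life comes to 78.6 h, and by the same reckoning the share of the pair that is target comes to 94.0%. Applied to what is neither dormant form nor starting material, that gives 88.1%, and that flask held 88.9%.

(The constants used here are made up; no experiment stands behind them.)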